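Ring B of the depside is a 2,4-dihydroxybenzoate carrying the oxoheptyl chain at C6, i.e. the dehydrogenated form of a 2,4-dioxocyclohexane-1-carboxylate. Disconnecting C1–C6 and C2–C3 leaves dibenzyl malonate (C1, C2 and the carboxyl) and an E-enone (C3–C6) whose side-chain ketone is masked as a dioxolane. One Michael–Dieckmann operation therefore builds the whole carbocycle with all four substituents of ring B in place, the carboxyl already as the benzyl ester needed at the end. After aromatisation this one resorcylate serves twice: directly as ring B and, after O-methylation, O-benzylation and saponification, as the ring A acid. Esterification, ketal hydrolysis and hydrogenolysis finish the synthesis.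

Key step: step 4

Remark on stereochemistry: the target is achiral; compounds 7 and 8 are racemic, their SMILES show relative configuration only, and both stereocentres vanish in step 5.
Assumption: sodium benzyloxide is used as its commercial 1 M solution in benzyl alcohol. Resorcylate 9 is divided, one part going to ring A (steps 6–8) and the other serving as the phenol partner in step 9.

Step 1
Reactants: 1 ethyl 3-oxooctanoate
Product: 2 ethyl 2-(2-pentyl-1,3-dioxolan-2-yl)acetate
Conditions: ethylene glycol (3 equiv), TsOH·H2O (cat.), toluene, reflux, azeotropic removal of water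
Reagents that add atoms: ethylene glycol, OCCO
Why: Acid-catalysed ketalisation driven by removal of water converts the ketone carbonyl of the β-keto ester into the dioxolane while the ester is untouched; no stereocentre is formed.

Step 2
Reactants: 2 ethyl 2-(2-pentyl-1,3-dioxolan-2-yl)acetate
Product: 3 2-(2-pentyl-1,3-dioxolan-2-yl)acetaldehyde
Conditions: i-Bu2AlH (DIBAL-H, 1.1 equiv), CH2Cl2, −78 °C; aq. KNaC4H4O6 work-up; used crude
Reagents that add atoms: none
Why: Partial ester reduction with DIBAL-H should stop at the aldehyde because the tetrahedral aluminium hemiacetal, further held by a dioxolane oxygen, persists at low temperature until hydrolytic work-up.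

Step 3
Reactants: 3 2-(2-pentyl-1,3-dioxolan-2-yl)acetaldehyde; 4 1-(triphenylphosphoranylidene)propan-2-one
Product: 5 (E)-5-(2-pentyl-1,3-dioxolan-2-yl)pent-3-en-2-one
Conditions: 4 (1.2 equiv), CH2Cl2, rt
Reagents that add atoms: none
Why: Wittig olefination with a ketone-stabilised ylide is mild enough to spare the β-alkoxy aldehyde and should give the E-alkene, as stabilised ylides do.

Step 4
Reactants: 5 (E)-5-(2-pentyl-1,3-dioxolan-2-yl)pent-3-en-2-one; 6 dibenzyl malonate
Product: 8 benzyl trans-2-hydroxy-4-oxo-6-[(2-pentyl-1,3-dioxolan-2-yl)methyl]cyclohex-2-ene-1-carboxylate (racemic), via acyclic Michael adduct 7 (not isolated)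
Conditions: 6 (1.05 equiv), NaOBn (0.1 equiv), THF, 0 °C to rt; then NaOBn (1.1 equiv, 1 M in BnOH), 60 °C; AcOH, H2O, 0 °C
Reagents that add atoms: none
Why: The malonate anion of 6 adds 1,4 to enone 5 to give 7 (C1–C6 formed); proton transfer then provides a small equilibrium share of the methyl ketone enolate, whose CH3-derived carbon acylates on one benzyl ester (C2–C3 formed) with loss of benzyloxide, and the sequence is pulled forward by formation of the stable vinylogous-acid sodium salt. The closest known reaction type is the classical malonate–enone Michael–Dieckmann synthesis of alkyl 6-alkyl-2,4-dioxocyclohexanecarboxylates (dihydroresorcylates). The six-membered ring closes in the 6-exo-trig mode, the only strain-free option, since closure through the internal C5 enolate would give a four-membered ring. The C6 stereocentre arises without control in the Michael stage (racemic), and C1, an epimerisable β-keto ester carbon, should settle under thermodynamic control trans to the C6 side chain; both are erased in step 5. The selectivities needed are conjugate over direct addition, secured by the soft stabilised nucleophile, and survival of the γ-CH2/ketal array of 5, secured by keeping alkoxide catalytic while enone is present and by matching benzyloxide to the benzyl esters so that transesterification is degenerate.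

Step 5
Reactants: 8 benzyl trans-2-hydroxy-4-oxo-6-[(2-pentyl-1,3-dioxolan-2-yl)methyl]cyclohex-2-ene-1-carboxylate
Product: 9 benzyl 2,4-dihydroxy-6-[(2-pentyl-1,3-dioxolan-2-yl)methyl]benzoate
Conditions: DDQ (1.1 equiv), dry 1,4-dioxane, 80 °C; filtration, aq. NaHCO3 wash
Reagents that add atoms: none
Why: DDQ dehydrogenation (hydride abstraction from C6 of the enolised β-keto ester, proton loss, tautomerisation) should give the benzenoid ring with aromatisation as driving force, while the anhydrous medium free of mineral acid spares the dioxolane and the benzyl ester and both stereocentres of 8 are erased.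

Step 6
Reactants: 9 benzyl 2,4-dihydroxy-6-[(2-pentyl-1,3-dioxolan-2-yl)methyl]benzoate
Product: 10 benzyl 2-hydroxy-4-methoxy-6-[(2-pentyl-1,3-dioxolan-2-yl)methyl]benzoate
Conditions: MeI (1.1 equiv), K2CO3 (1.2 equiv), acetone, reflux
Reagents that add atoms: iodomethane, CI
Why: Williamson etherification should take place at the 4-OH only, because the 2-OH is locked in a hydrogen bond to the ester carbonyl and is much less nucleophilic under these mild conditions.

Step 7
Reactants: 10 benzyl 2-hydroxy-4-methoxy-6-[(2-pentyl-1,3-dioxolan-2-yl)methyl]benzoate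
Product: 11 benzyl 2-(benzyloxy)-4-methoxy-6-[(2-pentyl-1,3-dioxolan-2-yl)methyl]benzoate
Conditions: BnBr (1.3 equiv), K2CO3 (2 equiv), DMF, 60 °C
Reagents that add atoms: benzyl bromide, BrCc1ccccc1
Why: Williamson benzylation in a dipolar aprotic solvent at elevated temperature overcomes the chelation of the remaining phenol and caps it with a group that leaves in the final hydrogenolysis.

Step 8
Reactants: 11 benzyl 2-(benzyloxy)-4-methoxy-6-[(2-pentyl-1,3-dioxolan-2-yl)methyl]benzoate
Product: 12 2-(benzyloxy)-4-methoxy-6-[(2-pentyl-1,3-dioxolan-2-yl)methyl]benzoic acid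
Conditions: KOH (5 equiv), DMSO/H2O, 90 °C; then cold aq. KHSO4 to pH 4
Reagents that add atoms: potassium hydroxide, [K+].[OH-]
Why: Saponification by poorly solvated hydroxide in aqueous DMSO cleaves even a doubly ortho-substituted benzoate, while the benzyl ether, methyl ether and base-stable dioxolane are untouched and the mild cold acidification keeps the ketal.

Step 9
Reactants: 12 2-(benzyloxy)-4-methoxy-6-[(2-pentyl-1,3-dioxolan-2-yl)methyl]benzoic acid; 9 benzyl 2,4-dihydroxy-6-[(2-pentyl-1,3-dioxolan-2-yl)methyl]benzoate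
Product: 13 benzyl 4-({2-(benzyloxy)-4-methoxy-6-[(2-pentyl-1,3-dioxolan-2-yl)methyl]benzoyl}oxy)-2-hydroxy-6-[(2-pentyl-1,3-dioxolan-2-yl)methyl]benzoate
Conditions: DCC (1.1 equiv), DMAP (0.2 equiv), CH2Cl2, 0 °C to rt
Reagents that add atoms: none
Why: In this Steglich esterification the acylpyridinium ion formed from the O-acylisourea should transfer the hindered aroyl group to the 4-OH of 9, the more nucleophilic hydroxyl because the 2-OH is hydrogen-bonded to the ester carbonyl, and the neutral medium leaves both dioxolanes intact.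

Step 10
Reactants: 13 benzyl 4-({2-(benzyloxy)-4-methoxy-6-[(2-pentyl-1,3-dioxolan-2-yl)methyl]benzoyl}oxy)-2-hydroxy-6-[(2-pentyl-1,3-dioxolan-2-yl)methyl]benzoate
Product: 14 benzyl 4-{[2-(benzyloxy)-4-methoxy-6-(2-oxoheptyl)benzoyl]oxy}-2-hydroxy-6-(2-oxoheptyl)benzoate
Conditions: 1 M HCl, THF, rt
Reagents that add atoms: water, O
Why: Acid-catalysed ketal hydrolysis in dilute aqueous acid at room temperature should release both ketones without touching the aryl ester, benzyl ester or benzyl ether, and with the carboxyl and the ring A phenol still blocked the ortho oxoalkyl groups have no free acid to lactonise with.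

Step 11
Reactants: 14 benzyl 4-{[2-(benzyloxy)-4-methoxy-6-(2-oxoheptyl)benzoyl]oxy}-2-hydroxy-6-(2-oxoheptyl)benzoate
Product: 15 microphyllinic acid, 2-hydroxy-4-{[2-hydroxy-4-methoxy-6-(2-oxoheptyl)benzoyl]oxy}-6-(2-oxoheptyl)benzoic acid
Conditions: H2 (1 atm), 10% Pd/C, EtOAc, rt
Reagents that add atoms: none
Why: Catalytic hydrogenolysis removes the benzyl ester and the benzyl ether together under neutral conditions that leave the aliphatic ketones and the depside ester alone and avoid decarboxylation of the salicylic acid.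

Compound list
1 | ethyl 3-oxooctanoate | CCCCCC(=O)CC(=O)OCC | starting material
2 | ethyl 2-(2-pentyl-1,3-dioxolan-2-yl)acetate | CCCCCC1(CC(=O)OCC)OCCO1 | intermediate
3 | 2-(2-pentyl-1,3-dioxolan-2-yl)acetaldehyde | CCCCCC1(CC=O)OCCO1 | intermediate
4 | 1-(triphenylphosphoranylidene)propan-2-one | CC(=O)C=P(c1ccccc1)(c1ccccc1)c1ccccc1 | starting material
5 | (E)-5-(2-pentyl-1,3-dioxolan-2-yl)pent-3-en-2-one | CC(=O)/C=C/CC1(CCCCC)OCCO1 | intermediate
6 | dibenzyl malonate | O=C(CC(=O)OCc1ccccc1)OCc1ccccc1 | starting material
7 | dibenzyl 2-[4-oxo-1-(2-pentyl-1,3-dioxolan-2-yl)pentan-2-yl]propanedioate (racemic, not isolated) | CC(=O)CC(CC1(CCCCC)OCCO1)C(C(=O)OCc1ccccc1)C(=O)OCc1ccccc1 | intermediate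
8 | benzyl trans-2-hydroxy-4-oxo-6-[(2-pentyl-1,3-dioxolan-2-yl)methyl]cyclohex-2-ene-1-carboxylate (racemic, one enantiomer drawn) | O=C(OCc1ccccc1)[C@@H]1C(O)=CC(=O)C[C@H]1CC1(CCCCC)OCCO1 | intermediate
9 | benzyl 2,4-dihydroxy-6-[(2-pentyl-1,3-dioxolan-2-yl)methyl]benzoate | O=C(OCc1ccccc1)c1c(O)cc(O)cc1CC1(CCCCC)OCCO1 | intermediate
10 | benzyl 2-hydroxy-4-methoxy-6-[(2-pentyl-1,3-dioxolan-2-yl)methyl]benzoate | COc1cc(O)c(C(=O)OCc2ccccc2)c(CC2(CCCCC)OCCO2)c1 | intermediate
11 | benzyl 2-(benzyloxy)-4-methoxy-6-[(2-pentyl-1,3-dioxolan-2-yl)methyl]benzoate | COc1cc(OCc2ccccc2)c(C(=O)OCc2ccccc2)c(CC2(CCCCC)OCCO2)c1 | intermediate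
12 | 2-(benzyloxy)-4-methoxy-6-[(2-pentyl-1,3-dioxolan-2-yl)methyl]benzoic acid | COc1cc(OCc2ccccc2)c(C(=O)O)c(CC2(CCCCC)OCCO2)c1 | intermediate
13 | benzyl 4-({2-(benzyloxy)-4-methoxy-6-[(2-pentyl-1,3-dioxolan-2-yl)methyl]benzoyl}oxy)-2-hydroxy-6-[(2-pentyl-1,3-dioxolan-2-yl)methyl]benzoate | COc1cc(OCc2ccccc2)c(C(=O)Oc2cc(O)c(C(=O)OCc3ccccc3)c(CC3(CCCCC)OCCO3)c2)c(CC2(CCCCC)OCCO2)c1 | intermediate
14 | benzyl 4-{[2-(benzyloxy)-4-methoxy-6-(2-oxoheptyl)benzoyl]oxy}-2-hydroxy-6-(2-oxoheptyl)benzoate | CCCCCC(=O)Cc1cc(OC(=O)c2c(OCc3ccccc3)cc(OC)cc2CC(=O)CCCCC)cc(O)c1C(=O)OCc1ccccc1 | intermediate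
15 | microphyllinic acid | CCCCCC(=O)Cc1cc(OC(=O)c2c(O)cc(OC)cc2CC(=O)CCCCC)cc(O)c1C(=O)O | target

Total step count: 11. Longest linear sequence: 11 steps (1 to 9 in steps 1–5, 9 to 12 in steps 6–8, then steps 9–11).

Steps most likely to fail

Step 4. The enone may be deprotonated at its γ-CH2 and open the dioxolane by vinylogous β-elimination, or the Michael adduct may revert or fail to close. The fallback sets out from aldehyde 3 and forms the ring through C1–C6 and C3–C4 instead. Wittig reaction of 3 with ethyl (triphenylphosphoranylidene)acetate in CH2Cl2 should give ethyl (E)-4-(2-pentyl-1,3-dioxolan-2-yl)but-2-enoate F1, a poorer carbon acid at its γ-position than the enone. Benzyl acetoacetate and NaOBn in THF/BnOH should then add to F1 to give 1-benzyl 5-ethyl 2-acetyl-3-[(2-pentyl-1,3-dioxolan-2-yl)methyl]pentanedioate F2, not isolated. The acetyl CH3 enolate of F2 closes onto the ethyl ester, and acidification returns the route to compound 8.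

Step 5. Hydride abstraction may be sluggish, the electron-rich product may be oxidised further, or the acidic hydroquinone formed may cost the dioxolane. The fallback sets out from 8 and replaces dehydrogenation by selenoxide elimination. The dianion of 8 (LiN(i-Pr)2, 2.2 equiv, THF, −78 °C) should be selenenylated by PhSeCl at C1, anti to the C6 side chain, giving benzyl 2-hydroxy-4-oxo-6-[(2-pentyl-1,3-dioxolan-2-yl)methyl]-1-(phenylselanyl)cyclohex-2-ene-1-carboxylate F3. Oxidation with H2O2 and pyridine in CH2Cl2 at 0 °C should give the corresponding selenoxide F4, not isolated. Syn-elimination across C1–C6, with the C6 hydrogen on the same face as selenium, and tautomerisation return the route to compound 9.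

Step 9. Acyl transfer from the doubly ortho-substituted acid may be slow enough for the O-acylisourea to rearrange to the N-acylurea, or for the chelated 2-OH to compete. The fallback sets out from 12 and uses a preformed acyl chloride made under neutral conditions that spare the ketal. Treatment of 12 with 1-chloro-N,N,2-trimethylprop-1-en-1-amine in CH2Cl2 at rt should give 2-(benzyloxy)-4-methoxy-6-[(2-pentyl-1,3-dioxolan-2-yl)methyl]benzoyl chloride F5. Adding F5 to 9 with Et3N and catalytic DMAP at 0 °C returns the route to compound 13.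

Further compounds
F1 | step 4 | ethyl (E)-4-(2-pentyl-1,3-dioxolan-2-yl)but-2-enoate | CCOC(=O)/C=C/CC1(CCCCC)OCCO1
F2 | step 4 | 1-benzyl 5-ethyl 2-acetyl-3-[(2-pentyl-1,3-dioxolan-2-yl)methyl]pentanedioate (racemic diastereomer mixture) | CCOC(=O)CC(CC1(CCCCC)OCCO1)C(C(C)=O)C(=O)OCc1ccccc1
F3 | step 5 | benzyl 2-hydroxy-4-oxo-6-[(2-pentyl-1,3-dioxolan-2-yl)methyl]-1-(phenylselanyl)cyclohex-2-ene-1-carboxylate (racemic, selenium trans to the C6 side chain) | O=C(OCc1ccccc1)[C@@]1([Se]c2ccccc2)C(O)=CC(=O)C[C@H]1CC1(CCCCC)OCCO1
F4 | step 5 | benzyl 2-hydroxy-4-oxo-6-[(2-pentyl-1,3-dioxolan-2-yl)methyl]-1-(phenylseleninyl)cyclohex-2-ene-1-carboxylate (racemic, configuration at selenium undefined) | O=C(OCc1ccccc1)[C@@]1([Se](=O)c2ccccc2)C(O)=CC(=O)C[C@H]1CC1(CCCCC)OCCO1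
F5 | step 9 | 2-(benzyloxy)-4-methoxy-6-[(2-pentyl-1,3-dioxolan-2-yl)methyl]benzoyl chloride | COc1cc(OCc2ccccc2)c(C(=O)Cl)c(CC2(CCCCC)OCCO2)c1
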